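**Retrosynthetic overview**

1. Septeremophilane G ⇒ O-demethylation of its C7 methyl enol ether ⇒ C3–O ester bond, made by trans-diaxial opening of a 2α,3α-epoxy dienone with (2E,4E,6S)-6-methylocta-2,4-dienoic acid (inverts C3, leaves the C2 hydroxyl).
2. Key step, one flask, two rings: ring A is closed onto an aromatic ring B by Pd-catalysed dearomative allylic alkylation at the methyl-bearing para carbon of a phenoxide (C4–C5 bond, quaternary C5), and the new C2=C3 alkene is epoxidised in situ to the oxirane.
3. Ring order: ring B is the benzene ring of creosol (bought, dearomatised in the key step); ring A and the oxirane then form in the same operation; the oxirane is opened in the following step.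
4. Cyclisation substrate ⇒ Z-allylic bis(methyl carbonate) ⇒ bromomethylated creosol carbonate + (S)-but-3-yn-2-ol (Cu coupling, semi-hydrogenation).
5. Acid ⇒ (S)-2-methylbutan-1-ol + triethyl 4-phosphonocrotonate (oxidation, vinylogous Horner–Wadsworth–Emmons, saponification).

Convention and assumption: locants C1–C10, C14 (methyl on C5) and C15 (methyl on C4) follow eremophilane numbering with the ester on C3; β is the face carrying C14; (S)-but-3-yn-2-ol and (S)-2-methylbutan-1-ol are taken as bought enantiopure.

**Route**

Step 1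
Reactants: 1 creosol (2-methoxy-4-methylphenol)
Product: 2 2-methoxy-4-methylphenyl methyl carbonate
Conditions: ClCO2Me, NaOH (aq), CH2Cl2, 0 °C
Reagents that add atoms: methyl chloroformate, COC(=O)Cl
Why: Schotten–Baumann O-acylation masks the phenol as an electron-poor carbonate, so that the methoxy group controls the next substitution and the phenoxide can be released later under neutral conditions.

Step 2
Reactants: 2 2-methoxy-4-methylphenyl methyl carbonate; 3 formaldehyde (used as paraformaldehyde)
Product: 4 5-(bromomethyl)-2-methoxy-4-methylphenyl methyl carbonate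
Conditions: (CH2O)n, HBr (33% in AcOH), 25 °C
Reagents that add atoms: hydrogen bromide, Br
Why: Blanc-type bromomethylation (electrophilic aromatic substitution) goes to the one position that is para to the methoxy group and ortho to the methyl group, because the position ortho to the carbonate is deactivated and the position between OMe and Me is sterically blocked.

Step 3
Reactants: 4 5-(bromomethyl)-2-methoxy-4-methylphenyl methyl carbonate; 5 (S)-but-3-yn-2-ol
Product: 6 5-[(4S)-4-hydroxypent-2-yn-1-yl]-2-methoxy-4-methylphenyl methyl carbonate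
Conditions: CuI (20 mol%), K2CO3, DMF, 25 °C
Reagents that add atoms: none
Why: Copper-acetylide alkylation by the activated benzylic bromide (Cu-catalysed sp–sp3 coupling) joins the arene to the chiral-pool unit without touching the carbinol stereocentre, which becomes C4.

Step 4
Reactants: 6 5-[(4S)-4-hydroxypent-2-yn-1-yl]-2-methoxy-4-methylphenyl methyl carbonate
Product: 7 5-[(2Z,4S)-4-hydroxypent-2-en-1-yl]-2-methoxy-4-methylphenyl methyl carbonate
Conditions: H2 (1 atm), Pd/CaCO3 poisoned with Pb(OAc)2, quinoline, EtOAc, 25 °C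
Reagents that add atoms: none
Why: Lindlar-type syn semi-hydrogenation stops at the Z-alkene, the geometry that later puts C1 in the anti position of the allyl unit so that a six-membered ring with a cis C2=C3 bond can close.

Step 5
Reactants: 7 5-[(2Z,4S)-4-hydroxypent-2-en-1-yl]-2-methoxy-4-methylphenyl methyl carbonate
Product: 8 2-methoxy-5-[(2Z,4S)-4-(methoxycarbonyloxy)pent-2-en-1-yl]-4-methylphenyl methyl carbonate
Conditions: ClCO2Me, pyridine, CH2Cl2, 0 °C
Reagents that add atoms: methyl chloroformate, COC(=O)Cl
Why: O-acylation turns the secondary allylic alcohol into an ionisable allylic carbonate whose decarboxylation supplies the methoxide that unmasks the phenoxide in step 6.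

Step 6
Reactants: 8 2-methoxy-5-[(2Z,4S)-4-(methoxycarbonyloxy)pent-2-en-1-yl]-4-methylphenyl methyl carbonate
Product: 10 (2R,3S,4R,5S)-2α,3α-epoxy-7-methoxy-11,12,13-trinoreremophila-6,9-dien-8-one, via trienone 9 (not isolated)
Conditions: Pd(PPh3)4 (5 mol%), CH2Cl2 (0.02 M), 25 °C; then mCPBA (1.5 equiv), 0 °C
Reagents that add atoms: mCPBA (3-chloroperoxybenzoic acid), OOC(=O)c1cccc(Cl)c1
Why: Proposed new method: zerovalent palladium ionises the allylic carbonate with inversion to a Z-derived allyl complex (C1 anti, methyl syn), the methoxide released on decarboxylation cleaves the aryl carbonate to dimethyl carbonate and a phenoxide, and this phenoxide attacks the allyl terminus C4 through its methyl-bearing para carbon C5 anti to palladium (net retention at C4, and because the C4 hydrogen sits over the arene while the C4 methyl points outward, C5 is set with C14 and C15 cis) to give trienone 9, whose only nucleophilic alkene C2=C3 is then epoxidised by the peracid from the face opposite the axial C14 methyl; the closest known reactions are the Tsuji–Trost-type intramolecular allylic dearomatisation of phenols to spirocyclohexadienones and the Prilezhaev epoxidation of steroidal 2-enes.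

Step 7
Reactants: 11 (S)-2-methylbutan-1-ol; 12 triethyl (E)-4-phosphonobut-2-enoate
Product: 14 ethyl (2E,4E,6S)-6-methylocta-2,4-dienoate, via (S)-2-methylbutanal 13 (not isolated)
Conditions: TEMPO (1 mol%), KBr (10 mol%), NaOCl, NaHCO3, CH2Cl2/H2O, 0 °C; then the dried organic phase added to 12 + LiN(SiMe3)2, THF, −78 to 0 °C
Reagents that add atoms: none
Why: Anelli oxidation gives the configurationally labile aldehyde without racemisation, and the vinylogous Horner–Wadsworth–Emmons olefination at low temperature builds the new C4=C5 bond E next to the preformed E C2=C3 bond, the C6 stereocentre coming unchanged from the chiral pool.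

Step 8
Reactants: 14 ethyl (2E,4E,6S)-6-methylocta-2,4-dienoate
Product: 15 (2E,4E,6S)-6-methylocta-2,4-dienoic acid
Conditions: LiOH, THF/H2O, 25 °C; then HCl (aq)
Reagents that add atoms: lithium hydroxide, [Li+].[OH-]
Why: Saponification followed by acidification frees the acid without touching the diene or the remote stereocentre.

Step 9
Reactants: 10 (2R,3S,4R,5S)-2α,3α-epoxy-7-methoxy-11,12,13-trinoreremophila-6,9-dien-8-one; 15 (2E,4E,6S)-6-methylocta-2,4-dienoic acid
Product: 16 (2R,3R,4R,5S)-2α-hydroxy-7-methoxy-8-oxo-11,12,13-trinoreremophila-6,9-dien-3β-yl (2E,4E,6S)-6-methylocta-2,4-dienoate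
Conditions: 15 (3 equiv), Cs2CO3 (15 mol%), DMF, 70 °C
Reagents that add atoms: none
Why: Carboxylate opening of the oxirane under Fürst–Plattner (trans-diaxial) control puts the nucleophile axially on C3 from the β face with inversion and leaves the oxygen on C2 as the axial 2α-hydroxyl, while the acid-buffered medium avoids deprotonation at C1.

Step 10
Reactants: 16 (2R,3R,4R,5S)-2α-hydroxy-7-methoxy-8-oxo-11,12,13-trinoreremophila-6,9-dien-3β-yl (2E,4E,6S)-6-methylocta-2,4-dienoate
Product: 17 septeremophilane G
Conditions: BCl3, CH2Cl2, −78 °C; then H2O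
Reagents that add atoms: none
Why: Chelation-assisted Lewis-acid ether cleavage (boron bound between the C8 carbonyl and the C7 methoxy oxygen, chloride removing the methyl group) unmasks the diosphenol at low temperature, where the ester, the secondary alcohol and the four ring stereocentres are not affected.

**Compound list**

1 | creosol (2-methoxy-4-methylphenol) | Cc1ccc(O)c(OC)c1 | starting material
2 | 2-methoxy-4-methylphenyl methyl carbonate | COC(=O)Oc1ccc(C)cc1OC | intermediate
3 | formaldehyde (paraformaldehyde) | C=O | starting material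
4 | 5-(bromomethyl)-2-methoxy-4-methylphenyl methyl carbonate | BrCc1cc(OC(=O)OC)c(OC)cc1C | intermediate
5 | (S)-but-3-yn-2-ol | C[C@H](O)C#C | starting material
6 | 5-[(4S)-4-hydroxypent-2-yn-1-yl]-2-methoxy-4-methylphenyl methyl carbonate | C[C@H](O)C#CCc1cc(OC(=O)OC)c(OC)cc1C | intermediate
7 | 5-[(2Z,4S)-4-hydroxypent-2-en-1-yl]-2-methoxy-4-methylphenyl methyl carbonate | C[C@H](O)/C=C\Cc1cc(OC(=O)OC)c(OC)cc1C | intermediate
8 | 2-methoxy-5-[(2Z,4S)-4-(methoxycarbonyloxy)pent-2-en-1-yl]-4-methylphenyl methyl carbonate | C[C@H](OC(=O)OC)/C=C\Cc1cc(OC(=O)OC)c(OC)cc1C | intermediate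
9 | (4S,5S)-7-methoxy-11,12,13-trinoreremophila-2,6,9-trien-8-one (cis C14/C15) | C[C@H]1C=CCC2=CC(=O)C(OC)=C[C@]12C | intermediate
10 | (2R,3S,4R,5S)-2α,3α-epoxy-7-methoxy-11,12,13-trinoreremophila-6,9-dien-8-one (oxirane anti to both methyls) | C[C@H]1[C@@H]3O[C@@H]3CC2=CC(=O)C(OC)=C[C@]12C | intermediate
11 | (S)-2-methylbutan-1-ol | CC[C@H](C)CO | starting material
12 | triethyl (E)-4-phosphonobut-2-enoate | CCOC(=O)/C=C/CP(=O)(OCC)OCC | starting material
13 | (S)-2-methylbutanal | CC[C@H](C)C=O | intermediate
14 | ethyl (2E,4E,6S)-6-methylocta-2,4-dienoate | CC[C@H](C)/C=C/C=C/C(=O)OCC | intermediate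
15 | (2E,4E,6S)-6-methylocta-2,4-dienoic acid | CC[C@H](C)/C=C/C=C/C(=O)O | intermediate
16 | (2R,3R,4R,5S)-2α-hydroxy-7-methoxy-8-oxo-11,12,13-trinoreremophila-6,9-dien-3β-yl (2E,4E,6S)-6-methylocta-2,4-dienoate | CC[C@H](C)/C=C/C=C/C(=O)O[C@H]1[C@H](O)CC2=CC(=O)C(OC)=C[C@]2(C)[C@H]1C | intermediate
17 | septeremophilane G, (2R,3R,4R,5S)-2α,7-dihydroxy-8-oxo-11,12,13-trinoreremophila-6,9-dien-3β-yl (2E,4E,6S)-6-methylocta-2,4-dienoate | CC[C@H](C)/C=C/C=C/C(=O)O[C@H]1[C@H](O)CC2=CC(=O)C(O)=C[C@]2(C)[C@H]1C | target

**Step count and risks**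

Total step count: 10. Longest linear sequence: 8 (steps 1, 2, 3, 4, 5, 6, 9, 10).

Steps most likely to fail:

Step 6. The phenoxide may close at the unsubstituted ortho carbon C9 and rearomatise, the allyl–palladium intermediate may lose a β-hydrogen to an aryl diene, or the base-sensitive trienone 9 may not survive to the peracid stage. The fallback changes both the electrophile and the medium: a palladium-free alkylative dearomatisation on a preformed oxirane. It sets out from 4, which is coupled (CuI, K2CO3, DMF) with bought (R)-but-3-yn-2-ol to give 5-[(4R)-4-hydroxypent-2-yn-1-yl]-2-methoxy-4-methylphenyl methyl carbonate F1. Semi-hydrogenation as in step 4 gives the (2Z,4R)-allylic alcohol F2. Hydroxyl-directed epoxidation (mCPBA, CH2Cl2, 0 °C, threo-selective for Z-allylic alcohols through allylic strain) gives the cis-epoxy alcohol F3, and MsCl/Et3N gives its methanesulfonate F4. K2CO3 in MeOH/THF at 25 °C then cleaves the aryl carbonate and the methanol-solvated phenoxide displaces the mesylate through C5 in a 6-exo SN2 reaction with inversion at C4 (hence the (R)-alcohol). The fallback comes back to the route at 10.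

Step 9. The opening may be slow at the hindered C3, may go to C2, or the oxirane may open from C1 under base. The fallback uses a cyclic sulfate in place of the oxirane as the C3 electrophile. It sets out from 9, isolated by stopping step 6 after the palladium stage. Dihydroxylation from the α face (OsO4 cat., NMO, acetone/H2O) gives the 2α,3α-diol F5, and SO2Cl2/Et3N (CH2Cl2, −78 °C) gives the cyclic sulfate F6. The cesium salt of 15 (DMF, 40 °C) opens F6 diaxially at C3 to the cesium 2α-sulfate monoester F7, which is hydrolysed with catalytic H2SO4 in THF/H2O. The fallback comes back to the route at 16.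

Step 10. The Lewis acid may dehydrate the β-hydroxy dienone or attack the dienoate. The fallback unmasks the diosphenol before the oxirane and the ester exist. It sets out from 9 (isolated), which is demethylated with BCl3 (CH2Cl2, −78 °C) to the free diosphenol (4S,5S)-7-hydroxy-11,12,13-trinoreremophila-2,6,9-trien-8-one F8. Epoxidation of C2=C3 with mCPBA gives the 2α,3α-epoxide F9, which is opened with 15 under the conditions of step 9. The fallback comes back to the route at 17.

**Further compounds**

F1 | step 6 | 5-[(4R)-4-hydroxypent-2-yn-1-yl]-2-methoxy-4-methylphenyl methyl carbonate | C[C@@H](O)C#CCc1cc(OC(=O)OC)c(OC)cc1C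
F2 | step 6 | 5-[(2Z,4R)-4-hydroxypent-2-en-1-yl]-2-methoxy-4-methylphenyl methyl carbonate | C[C@@H](O)/C=C\Cc1cc(OC(=O)OC)c(OC)cc1C
F3 | step 6 | 5-{[(2R,3S)-3-[(1R)-1-hydroxyethyl]oxiran-2-yl]methyl}-2-methoxy-4-methylphenyl methyl carbonate (threo, cis-oxirane) | C[C@@H](O)[C@@H]1O[C@@H]1Cc1cc(OC(=O)OC)c(OC)cc1C
F4 | step 6 | methanesulfonate of F3 | C[C@@H](OS(C)(=O)=O)[C@@H]1O[C@@H]1Cc1cc(OC(=O)OC)c(OC)cc1C
F5 | step 9 | 2α,3α-dihydroxy-7-methoxy-11,12,13-trinoreremophila-6,9-dien-8-one (both hydroxyls anti to the methyls) | C[C@H]1[C@H](O)[C@H](O)CC2=CC(=O)C(OC)=C[C@]12C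
F6 | step 9 | 2α,3α-cyclic sulfate of F5 | C[C@H]1[C@@H]3OS(=O)(=O)O[C@@H]3CC2=CC(=O)C(OC)=C[C@]12C
F7 | step 9 | cesium salt of the 2α-sulfate monoester of 16 | CC[C@H](C)/C=C/C=C/C(=O)O[C@H]1[C@H](OS(=O)(=O)[O-])CC2=CC(=O)C(OC)=C[C@]2(C)[C@H]1C.[Cs+]
F8 | step 10 | (4S,5S)-7-hydroxy-11,12,13-trinoreremophila-2,6,9-trien-8-one | C[C@H]1C=CCC2=CC(=O)C(O)=C[C@]12C
F9 | step 10 | 2α,3α-epoxy-7-hydroxy-11,12,13-trinoreremophila-6,9-dien-8-one | C[C@H]1[C@@H]3O[C@@H]3CC2=CC(=O)C(O)=C[C@]12C
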